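The 4'-hydroxyphenyl B ring is not brought in as an aryl unit but grown on the chromone. The ring at C2 of the pyranone (C) ring is disconnected across C1'–C6' and C2'–C3' to a C2-ethynyl group and a 1-methoxy-3-silyloxybutadiene. The polarised chain O=C4–C3=C2–C1'≡C2' makes the alkyne terminus C2' electrophilic. One [4+2] cycloaddition, followed by loss of methanol and of the silyl group, therefore forms the whole benzene ring and places the free hydroxyl para to C2. The dienophile, 2-ethynyl-5,6,7,8-tetramethoxychromen-4-one, is made from 1,2,3,4-tetramethoxybenzene through a hydroxyacetophenone and a chromone-2-carbaldehyde.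

Key step: step 6

Remark on stereochemistry: the target has no stereocentre and no stable stereoaxis, so no enantiocontrol is needed; the one sp3 centre of the cycloadduct is erased on aromatisation.
Remark on atom labels: C1' and C2' are the two former alkyne carbons, so the C1'–C2' bond is already present; the cycloaddition forms C1'–C6' and C2'–C3', while C3'–C4', C4'–C5' and C5'–C6' come from the diene.
Remark on design: the C2 aldehyde is carried in as a diethyl acetal by the Claisen partner, so no hydride reagent has to distinguish an ester from the C4 carbonyl of a chromone.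

Step 1
Reactants: 1 1,2,3,4-tetramethoxybenzene
Product: 3 2,3,4,5-tetramethoxybenzaldehyde, via iminium salt 2 (not isolated)
Conditions: POCl3, DMF, 0 °C to 80 °C; then H2O, rt
Reagents that add atoms: N,N-dimethylformamide CN(C)C=O; water O
Why: Vilsmeier–Haack formylation, in which the electron-rich arene attacks the chloroiminium ion at one of its two equivalent free positions (ortho to one methoxy group, para to another) and the formyl group then deactivates the ring against a second substitution.

Step 2
Reactants: 3 2,3,4,5-tetramethoxybenzaldehyde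
Product: 5 2,3,4,5-tetramethoxyphenol, via aryl formate 4 (not isolated)
Conditions: mCPBA (1.2 equiv), CH2Cl2, 0 °C to rt; then MeOH, HCl (cat.), rt
Reagents that add atoms: 3-chloroperoxybenzoic acid OOC(=O)c1cccc(Cl)c1
Why: Baeyer–Villiger (Dakin-type) oxidation, in which the electron-rich aryl group migrates in preference to hydrogen in the tetrahedral peracid adduct and the resulting aryl formate is cleaved by acid-catalysed methanolysis.

Step 3
Reactants: 5 2,3,4,5-tetramethoxyphenol
Product: 6 1-(2-hydroxy-3,4,5,6-tetramethoxyphenyl)ethan-1-one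
Conditions: AcOH, BF3·OEt2, 70 °C; aqueous work-up
Reagents that add atoms: acetic acid CC(=O)O
Why: BF3-mediated Friedel–Crafts (Fries-type) C-acylation of a phenol, where the only unsubstituted ring carbon lies ortho to the hydroxyl, so the regiochemistry is fixed and the chelated ortho-hydroxy ketone is the stable product.

Step 4
Reactants: 6 1-(2-hydroxy-3,4,5,6-tetramethoxyphenyl)ethan-1-one; 7 ethyl 2,2-diethoxyacetate
Product: 10 5,6,7,8-tetramethoxy-4-oxo-4H-chromene-2-carbaldehyde, via diketone 8 (not isolated), via acetal chromone 9 (not isolated)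
Conditions: NaH (3.5 equiv), THF, 0 °C to reflux; then AcOH/aq. HCl, 60 °C
Reagents that add atoms: water O
Why: Crossed Claisen condensation of the phenoxide–enolate of 6 with ester 7, followed by acid-catalysed cyclodehydration of the o-hydroxyaryl 1,3-diketone to the 4-pyranone ring (the classical chromone synthesis) and hydrolysis of the diethyl acetal, which gives the C2 aldehyde without any redox step.

Step 5
Reactants: 10 5,6,7,8-tetramethoxy-4-oxo-4H-chromene-2-carbaldehyde
Product: 11 2-ethynyl-5,6,7,8-tetramethoxy-4H-chromen-4-one
Conditions: dimethyl (1-diazo-2-oxopropyl)phosphonate (1.3 equiv), K2CO3, MeOH/THF, 0 °C to rt; quench with aq. NH4Cl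
Reagents that add atoms: dimethyl (1-diazo-2-oxopropyl)phosphonate CC(=O)C(=[N+]=[N-])P(=O)(OC)OC
Why: Seyferth–Gilbert homologation in the Ohira–Bestmann variant, in which the diazomethylphosphonate anion generated in the flask adds to the aldehyde (far more electrophilic than the vinylogous-ester C4 carbonyl), olefination gives a diazoalkene, and loss of N2 with 1,2-hydrogen shift of the alkylidene carbene gives the terminal alkyne.

Step 6
Reactants: 11 2-ethynyl-5,6,7,8-tetramethoxy-4H-chromen-4-one; 12 (E)-1-methoxy-3-(trimethylsilyloxy)buta-1,3-diene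
Product: 15 4'-hydroxy-5,6,7,8-tetramethoxyflavone (target), via cycloadduct 13 (not isolated), via silyl ether 14 (not isolated)
Conditions: 12 (3 equiv), BHT (cat.), toluene, 110 °C, sealed tube; then 1 M HCl, THF, rt
Reagents that add atoms: none
Why: Proposed new method: a thermal normal-demand [4+2] cycloaddition with unequal bond formation in the transition state, in which the CH2 terminus of the diene (largest HOMO coefficient) bonds to C2', the δ-carbon of the O=C4–C3=C2–C1'≡C2' acceptor, and the methoxy-bearing diene carbon closes onto C1'; the 1,4-cyclohexadiene 13 then expels methanol to the aryl silyl ether 14, which dilute acid cleaves to the phenol. The closest known reaction type is the Diels–Alder/aromatisation of 1-methoxy-3-silyloxybutadienes with acetylenic ketones and esters to para-acylphenols, which has not been shown for an alkyne activated only through an intervening chromone C2=C3 bond. One six-membered carbocycle is closed by intermolecular cycloaddition through the bonds C2'–C3' and C1'–C6'. The sp3 centre formed at C6' is racemic and disappears on aromatisation, so nothing has to be controlled there. The step needs regioselectivity (4'- and not 3'-hydroxyl), which should follow from pairing the nucleophilic diene terminus with the electrophilic C2', and chemoselectivity for the alkyne, which should follow from the rod-like ethynyl group being sterically open while C2=C3 is trisubstituted and carries the donor ring oxygen and the C4 carbonyl is inert to uncatalysed hetero-cycloaddition. No Lewis acid is used, because carbonyl activation would make C2 a benzopyrylium-type electrophile and divert the silyl enol ether to conjugate addition; the 4'-hydroxyl needs no protection since it appears only as the ring forms.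

Compound list
1 | 1,2,3,4-tetramethoxybenzene | COc1ccc(OC)c(OC)c1OC | starting material
2 | N,N-dimethyl-(2,3,4,5-tetramethoxybenzylidene)iminium dichlorophosphate | C[N+](C)=Cc1cc(OC)c(OC)c(OC)c1OC.[O-]P(=O)(Cl)Cl | intermediate (not isolated)
3 | 2,3,4,5-tetramethoxybenzaldehyde | COc1cc(C=O)c(OC)c(OC)c1OC | intermediate
4 | 2,3,4,5-tetramethoxyphenyl formate | COc1cc(OC=O)c(OC)c(OC)c1OC | intermediate (not isolated)
5 | 2,3,4,5-tetramethoxyphenol | COc1cc(O)c(OC)c(OC)c1OC | intermediate
6 | 1-(2-hydroxy-3,4,5,6-tetramethoxyphenyl)ethan-1-one | CC(=O)c1c(O)c(OC)c(OC)c(OC)c1OC | intermediate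
7 | ethyl 2,2-diethoxyacetate | CCOC(OCC)C(=O)OCC | starting material
8 | 4,4-diethoxy-1-(2-hydroxy-3,4,5,6-tetramethoxyphenyl)butane-1,3-dione | CCOC(OCC)C(=O)CC(=O)c1c(O)c(OC)c(OC)c(OC)c1OC | intermediate (not isolated)
9 | 2-(diethoxymethyl)-5,6,7,8-tetramethoxy-4H-chromen-4-one | CCOC(OCC)c1cc(=O)c2c(OC)c(OC)c(OC)c(OC)c2o1 | intermediate (not isolated)
10 | 5,6,7,8-tetramethoxy-4-oxo-4H-chromene-2-carbaldehyde | O=Cc1cc(=O)c2c(OC)c(OC)c(OC)c(OC)c2o1 | intermediate
11 | 2-ethynyl-5,6,7,8-tetramethoxy-4H-chromen-4-one | C#Cc1cc(=O)c2c(OC)c(OC)c(OC)c(OC)c2o1 | intermediate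
12 | (E)-1-methoxy-3-(trimethylsilyloxy)buta-1,3-diene | CO/C=C/C(=C)O[Si](C)(C)C | starting material
13 | 2-[6-methoxy-4-(trimethylsilyloxy)cyclohexa-1,4-dien-1-yl]-5,6,7,8-tetramethoxy-4H-chromen-4-one (racemic at the methoxy-bearing carbon) | COC1C=C(O[Si](C)(C)C)CC=C1c1cc(=O)c2c(OC)c(OC)c(OC)c(OC)c2o1 | intermediate (not isolated)
14 | 5,6,7,8-tetramethoxy-2-[4-(trimethylsilyloxy)phenyl]-4H-chromen-4-one | C[Si](C)(C)Oc1ccc(cc1)-c1cc(=O)c2c(OC)c(OC)c(OC)c(OC)c2o1 | intermediate (not isolated)
15 | 4'-hydroxy-5,6,7,8-tetramethoxyflavone | COc1c(OC)c(OC)c2c(=O)cc(-c3ccc(O)cc3)oc2c1OC | target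

Total step count: 6
Longest linear sequence: 6 steps (1 to 15)

Steps most likely to fail

Step 6. The alkyne is activated only through the chromone double bond and may react too slowly, so that thermal decay or oligomerisation of the diene and of the ynenone outruns cycloaddition; bond formation in the reverse orientation would lead to the 3'-phenol. The fallback leaves the cycloaddition and attaches a preformed B ring by known flavone chemistry. It sets out from 6: Claisen–Schmidt condensation with 4-(benzyloxy)benzaldehyde (KOH, EtOH, rt) should give (E)-3-[4-(benzyloxy)phenyl]-1-(2-hydroxy-3,4,5,6-tetramethoxyphenyl)prop-2-en-1-one F1. Oxidative cyclisation with catalytic I2 in DMSO at 120 °C should give 2-[4-(benzyloxy)phenyl]-5,6,7,8-tetramethoxy-4H-chromen-4-one F2. Hydrogenolysis (H2, Pd/C, EtOAc/MeOH, rt) returns to the route at 15.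

Step 5. Methoxide may attack C2 of the electrophilic chromone aldehyde and open the pyranone ring, or methanol may add in conjugate fashion to the newly formed ethynyl group, which is electrophilic at its terminus. The fallback avoids alcoholic base by olefination and elimination. It sets out from 10: Wittig reaction with the ylide from (bromomethyl)triphenylphosphonium bromide and KOtBu (THF, −78 °C) should give (Z)-2-(2-bromovinyl)-5,6,7,8-tetramethoxy-4H-chromen-4-one F3. Anti-dehydrobromination with DBU (MeCN, rt to 50 °C) returns to the route at 11.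

Step 4. The Claisen condensation at the di-ortho-substituted acetophenone may stall, or the aldehyde may be lost through hydrate formation and self-condensation during the combined acid cyclisation and acetal hydrolysis. The fallback reaches the aldehyde through an ester and an alcohol. It sets out from 6: condensation with diethyl oxalate (NaOEt, EtOH) should give ethyl 4-(2-hydroxy-3,4,5,6-tetramethoxyphenyl)-2,4-dioxobutanoate F4, which is not isolated. Cyclodehydration (HCl, EtOH, reflux) should give ethyl 5,6,7,8-tetramethoxy-4-oxo-4H-chromene-2-carboxylate F5. Selective reduction of the activated ester (NaBH4, MeOH, 0 °C) should give 2-(hydroxymethyl)-5,6,7,8-tetramethoxy-4H-chromen-4-one F6. Oxidation with activated MnO2 (CH2Cl2, rt) returns to the route at 10.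

Further compounds
F1 | step 6 | (E)-3-[4-(benzyloxy)phenyl]-1-(2-hydroxy-3,4,5,6-tetramethoxyphenyl)prop-2-en-1-one | COc1c(O)c(C(=O)/C=C/c2ccc(OCc3ccccc3)cc2)c(OC)c(OC)c1OC
F2 | step 6 | 2-[4-(benzyloxy)phenyl]-5,6,7,8-tetramethoxy-4H-chromen-4-one | COc1c(OC)c(OC)c2c(=O)cc(-c3ccc(OCc4ccccc4)cc3)oc2c1OC
F3 | step 5 | (Z)-2-(2-bromovinyl)-5,6,7,8-tetramethoxy-4H-chromen-4-one | Br/C=C\c1cc(=O)c2c(OC)c(OC)c(OC)c(OC)c2o1
F4 | step 4 | ethyl 4-(2-hydroxy-3,4,5,6-tetramethoxyphenyl)-2,4-dioxobutanoate | CCOC(=O)C(=O)CC(=O)c1c(O)c(OC)c(OC)c(OC)c1OC
F5 | step 4 | ethyl 5,6,7,8-tetramethoxy-4-oxo-4H-chromene-2-carboxylate | CCOC(=O)c1cc(=O)c2c(OC)c(OC)c(OC)c(OC)c2o1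
F6 | step 4 | 2-(hydroxymethyl)-5,6,7,8-tetramethoxy-4H-chromen-4-one | OCc1cc(=O)c2c(OC)c(OC)c(OC)c(OC)c2o1
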